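**Retrosynthetic overview**
- The target comes from its 3',5'-bis-TIPS ether by fluoride desilylation. The pyranone C ring, the only ring built and the last one formed, is closed by oxidative O1–C2 cyclisation of a 2'-hydroxy-α-methoxychalcone.
- Key disconnection C3–C4. C4 is the carbonyl carbon of 2-hydroxy-3,4,5,6-tetramethoxybenzaldehyde. C3 is the α-lithiated carbon of an (E)-β-methoxystyrene, a masked acyl anion whose polarity-reversing OMe is kept as the 3-OMe of the target.
- The enol ether comes from Wittig methoxymethylenation of TIPS-protected 3,5-dihydroxy-4-methoxybenzaldehyde.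
- The A-ring aldehyde comes from ortho-formylation of 2,3,4,5-tetramethoxyphenol, itself made by ortho-lithiation/borylation/oxidation of 1,2,3,4-tetramethoxybenzene.
- Rings A and B are bought as benzenes.

Assumption: the target has no stereocentre or stereogenic axis, so "single enantiomer" is taken to mean the achiral compound as drawn.

**Route**

Step 1
Reactants: 1 1,2,3,4-tetramethoxybenzene
Product: 4 2,3,4,5-tetramethoxyphenol, via aryllithium 2 (not isolated), via boronate ester 3 (not isolated)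
Conditions: n-BuLi, TMEDA, THF, 0 °C → rt; B(OMe)3, −78 °C → rt; AcOH, 30% aq. H2O2, 0 °C → rt
Reagents that add atoms: hydrogen peroxide, OO
Why: Directed ortho-metalation puts lithium on the only type of ring C–H, and borylation followed by boronate oxidation (1,2-aryl shift to oxygen) gives the phenol; no stereocentre is formed.

Step 2
Reactants: 4 2,3,4,5-tetramethoxyphenol
Product: 5 2-hydroxy-3,4,5,6-tetramethoxybenzaldehyde
Conditions: MgCl2, Et3N, (CH2O)n, MeCN, reflux; 1 M HCl work-up
Reagents that add atoms: paraformaldehyde (formaldehyde), C=O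
Why: Magnesium-mediated ortho-formylation (Casnati–Skattebøl) delivers formaldehyde from the Mg phenoxide to the single free ortho carbon, and a second CH2O oxidises the salicyl alcohol to the aldehyde; no stereocentre.

Step 3
Reactants: 6 3,5-dihydroxy-4-methoxybenzaldehyde
Product: 7 4-methoxy-3,5-bis[(triisopropylsilyl)oxy]benzaldehyde
Conditions: TIPSCl (2.5 equiv), imidazole, DMF, rt
Reagents that add atoms: triisopropylsilyl chloride, CC(C)[Si](Cl)(C(C)C)C(C)C
Why: Standard phenol silylation; TIPS is chosen because it survives t-BuLi, has no benzylic protons and does not direct ring lithiation.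

Step 4
Reactants: 7 4-methoxy-3,5-bis[(triisopropylsilyl)oxy]benzaldehyde
Product: 8 (E)-2-methoxy-5-(2-methoxyethenyl)-1,3-bis[(triisopropylsilyl)oxy]benzene
Conditions: Ph3P(CH2OMe)Cl, NaHMDS, THF, 0 °C; then 7, 0 °C → rt; E isomer separated from Z (about 1:1) on Et3N-deactivated silica
Reagents that add atoms: (methoxymethyl)triphenylphosphonium chloride, COC[P+](c1ccccc1)(c1ccccc1)c1ccccc1.[Cl-]
Why: Wittig methoxymethylenation of an aromatic aldehyde with the non-stabilised ylide gives the enol ether as an E/Z mixture, and only the E isomer is carried on because the Z isomer has its β-H anti to OMe and is prone to base-induced loss of methoxide; no stereocentre.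

Step 5
Reactants: 8 (E)-2-methoxy-5-(2-methoxyethenyl)-1,3-bis[(triisopropylsilyl)oxy]benzene; 5 2-hydroxy-3,4,5,6-tetramethoxybenzaldehyde
Product: 11 rac-(E)-1-(2-hydroxy-3,4,5,6-tetramethoxyphenyl)-2-methoxy-3-{4-methoxy-3,5-bis[(triisopropylsilyl)oxy]phenyl}prop-2-en-1-ol, via vinyllithium 9 (not isolated), via sodium phenoxide 10 (not isolated)
Conditions: 8 (1.2 equiv), t-BuLi (1.15 equiv), THF, −78 → −40 → −78 °C; 5 + NaH (1.05 equiv), THF, 0 °C, cannulated in; −78 → −10 °C; sat. NH4Cl; crude product used directly (excess 8 recovered)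
Reagents that add atoms: none
Why: Proposed new method: α-deprotonation of a β-aryl enol ether is not routine, but the vinylic H geminal to OMe is the kinetically most acidic site (inductive activation plus Li–O pre-coordination, as in the t-BuLi α-lithiation of methyl vinyl ether and 1-alkoxydienes and the C2-lithiation of benzofuran), the E geometry keeps the other vinylic H syn to OMe so anti-elimination to the arylalkyne is disfavoured, and the TIPS ethers block ring lithiation; the resulting α-methoxyvinyllithium is a masked acyl anion (ArCH2C(=O)⁻) that adds 1,2 to the aldehyde of the pre-formed phenoxide and so joins C3, already at the carbonyl oxidation level, to the carbonyl carbon C4, with the one carbinol stereocentre formed without control (racemic) and erased in step 6; closest known reaction type: addition of α-alkoxyvinyllithium acyl-anion equivalents to aldehydes.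

Step 6
Reactants: 11 rac-(E)-1-(2-hydroxy-3,4,5,6-tetramethoxyphenyl)-2-methoxy-3-{4-methoxy-3,5-bis[(triisopropylsilyl)oxy]phenyl}prop-2-en-1-ol
Product: 12 (E)-1-(2-hydroxy-3,4,5,6-tetramethoxyphenyl)-2-methoxy-3-{4-methoxy-3,5-bis[(triisopropylsilyl)oxy]phenyl}prop-2-en-1-one
Conditions: activated MnO2 (15 equiv), CH2Cl2, rt
Reagents that add atoms: none
Why: MnO2 oxidation is selective for the doubly activated (benzylic and allylic) secondary alcohol under neutral conditions, leaves the enol ether, silyl ethers and fully substituted phenol alone, and removes the only stereocentre.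

Step 7
Reactants: 12 (E)-1-(2-hydroxy-3,4,5,6-tetramethoxyphenyl)-2-methoxy-3-{4-methoxy-3,5-bis[(triisopropylsilyl)oxy]phenyl}prop-2-en-1-one
Product: 13 3,5,6,7,8-pentamethoxy-2-{4-methoxy-3,5-bis[(triisopropylsilyl)oxy]phenyl}-4H-chromen-4-one
Conditions: I2 (10 mol %), DMSO, 120 °C; aq. Na2S2O3 work-up
Reagents that add atoms: none
Why: Iodine/DMSO oxidative cyclisation of a 2'-hydroxychalcone (oxa-Michael closure, C3 iodination, loss of HI, with I2 regenerated by DMSO) is the standard route to polymethoxyflavones; the alkene geometry of 12 is irrelevant and no stereocentre remains.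

Step 8
Reactants: 13 3,5,6,7,8-pentamethoxy-2-{4-methoxy-3,5-bis[(triisopropylsilyl)oxy]phenyl}-4H-chromen-4-one
Product: 14 2-(3,5-dihydroxy-4-methoxyphenyl)-3,5,6,7,8-pentamethoxy-4H-chromen-4-one (3',5'-dihydroxy-3,5,6,7,8,4'-hexamethoxyflavone)
Conditions: TBAF (2.4 equiv), AcOH (2.4 equiv), THF, 0 °C → rt
Reagents that add atoms: none
Why: Fluoride cleavage of aryl silyl ethers, buffered with acetic acid so the flavone and its methyl ethers are not touched; the product is achiral.

**Compound list**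
1 | 1,2,3,4-tetramethoxybenzene | COc1ccc(OC)c(OC)c1OC | starting material
2 | (2,3,4,5-tetramethoxyphenyl)lithium | [Li]c1cc(OC)c(OC)c(OC)c1OC | intermediate (not isolated)
3 | dimethyl (2,3,4,5-tetramethoxyphenyl)boronate | COB(OC)c1cc(OC)c(OC)c(OC)c1OC | intermediate (not isolated)
4 | 2,3,4,5-tetramethoxyphenol | Oc1cc(OC)c(OC)c(OC)c1OC | intermediate
5 | 2-hydroxy-3,4,5,6-tetramethoxybenzaldehyde | O=Cc1c(O)c(OC)c(OC)c(OC)c1OC | intermediate
6 | 3,5-dihydroxy-4-methoxybenzaldehyde | COc1c(O)cc(C=O)cc1O | starting material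
7 | 4-methoxy-3,5-bis[(triisopropylsilyl)oxy]benzaldehyde | COc1c(O[Si](C(C)C)(C(C)C)C(C)C)cc(C=O)cc1O[Si](C(C)C)(C(C)C)C(C)C | intermediate
8 | (E)-2-methoxy-5-(2-methoxyethenyl)-1,3-bis[(triisopropylsilyl)oxy]benzene | CO/C=C/c1cc(O[Si](C(C)C)(C(C)C)C(C)C)c(OC)c(O[Si](C(C)C)(C(C)C)C(C)C)c1 | intermediate
9 | [(E)-1-methoxy-2-{4-methoxy-3,5-bis[(triisopropylsilyl)oxy]phenyl}ethenyl]lithium (Li cis to the aryl group) | CO/C([Li])=C/c1cc(O[Si](C(C)C)(C(C)C)C(C)C)c(OC)c(O[Si](C(C)C)(C(C)C)C(C)C)c1 | intermediate (not isolated)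
10 | sodium 2-formyl-3,4,5,6-tetramethoxyphenolate | [Na+].[O-]c1c(C=O)c(OC)c(OC)c(OC)c1OC | intermediate (not isolated)
11 | rac-(E)-1-(2-hydroxy-3,4,5,6-tetramethoxyphenyl)-2-methoxy-3-{4-methoxy-3,5-bis[(triisopropylsilyl)oxy]phenyl}prop-2-en-1-ol (carbinol centre racemic) | CO/C(=C/c1cc(O[Si](C(C)C)(C(C)C)C(C)C)c(OC)c(O[Si](C(C)C)(C(C)C)C(C)C)c1)C(O)c1c(O)c(OC)c(OC)c(OC)c1OC | intermediate
12 | (E)-1-(2-hydroxy-3,4,5,6-tetramethoxyphenyl)-2-methoxy-3-{4-methoxy-3,5-bis[(triisopropylsilyl)oxy]phenyl}prop-2-en-1-one | CO/C(=C/c1cc(O[Si](C(C)C)(C(C)C)C(C)C)c(OC)c(O[Si](C(C)C)(C(C)C)C(C)C)c1)C(=O)c1c(O)c(OC)c(OC)c(OC)c1OC | intermediate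
13 | 3,5,6,7,8-pentamethoxy-2-{4-methoxy-3,5-bis[(triisopropylsilyl)oxy]phenyl}-4H-chromen-4-one | COc1c(O[Si](C(C)C)(C(C)C)C(C)C)cc(-c2oc3c(OC)c(OC)c(OC)c(OC)c3c(=O)c2OC)cc1O[Si](C(C)C)(C(C)C)C(C)C | intermediate
14 | 2-(3,5-dihydroxy-4-methoxyphenyl)-3,5,6,7,8-pentamethoxy-4H-chromen-4-one | COc1c(O)cc(-c2oc3c(OC)c(OC)c(OC)c(OC)c3c(=O)c2OC)cc1O | target

**Totals**
Total step count: 8.
Longest linear sequence: 6 steps (1 → 4 → 5 → 11 → 12 → 13 → 14, i.e. steps 1, 2, 5, 6, 7, 8).

**Three steps most likely to fail, with fallbacks**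

Step 5 (key coupling). The α-lithiation of 8 may be diverted to loss of LiOMe (arylalkyne), or the hindered, deactivated phenoxide-aldehyde 10 may add slowly. Fallback, setting out from 5 (through its salt 10) and from 7, and coming back at 13: the same C3–C4 bond is made with a phosphorus-stabilised α-methoxy carbanion. Diethyl (methoxymethyl)phosphonate is lithiated (LDA, THF, −78 °C) and added to 10, with a cold quench, to give diethyl [2-hydroxy-2-(2-hydroxy-3,4,5,6-tetramethoxyphenyl)-1-methoxyethyl]phosphonate F1. Oxidation (MnO2 or Dess–Martin periodinane) gives diethyl [2-(2-hydroxy-3,4,5,6-tetramethoxyphenyl)-1-methoxy-2-oxoethyl]phosphonate F2. Horner–Wadsworth–Emmons olefination of F2 with aldehyde 7 (NaH, 2.1 equiv, THF) gives (Z)-1-(2-hydroxy-3,4,5,6-tetramethoxyphenyl)-2-methoxy-3-{4-methoxy-3,5-bis[(triisopropylsilyl)oxy]phenyl}prop-2-en-1-one F3, the geometric isomer of 12. F3 is cyclised under the step 7 conditions and rejoins the route at 13.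

Step 6 (oxidation). Diol 11 is an electron-rich o-hydroxybenzylic alcohol next to an enol ether and may ionise (o-quinone methide, 2H-chromene) before it is oxidised. Fallback, setting out from 5 and coming back at 12: the A-ring partner is raised to the acid oxidation level so that no alcohol is formed. Pinnick oxidation of 5 (NaClO2, NaH2PO4, 2-methyl-2-butene, t-BuOH/H2O) gives 2-hydroxy-3,4,5,6-tetramethoxybenzoic acid F4. Coupling with MeNH(OMe)·HCl (CDI, CH2Cl2) gives 2-hydroxy-N,3,4,5,6-pentamethoxy-N-methylbenzamide F5. F5 is deprotonated with NaH to sodium 2-[methoxy(methyl)carbamoyl]-3,4,5,6-tetramethoxyphenolate F6, which is acylated by vinyllithium 9 (THF, −78 → 0 °C) to give chalcone 12 directly after NH4Cl work-up.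

Step 7 (oxidative cyclisation). The α-methoxy enone is a weak oxa-Michael acceptor, and HI formed in situ may erode the TIPS ethers and iodinate the freed ring. Fallback, setting out from 12 and coming back at 13: ring closure and dehydrogenation are separated. NaOAc in refluxing EtOH closes 12 to rac-trans-3,5,6,7,8-pentamethoxy-2-{4-methoxy-3,5-bis[(triisopropylsilyl)oxy]phenyl}chroman-4-one F7. Iodine-free dehydrogenation of F7 (DDQ, dioxane, reflux, or Pd(TFA)2/DMSO/O2) gives 13.

**Further compounds**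
F1 | step 5 | diethyl [2-hydroxy-2-(2-hydroxy-3,4,5,6-tetramethoxyphenyl)-1-methoxyethyl]phosphonate (racemic diastereomer mixture) | CCOP(=O)(OCC)C(OC)C(O)c1c(O)c(OC)c(OC)c(OC)c1OC
F2 | step 5 | diethyl [2-(2-hydroxy-3,4,5,6-tetramethoxyphenyl)-1-methoxy-2-oxoethyl]phosphonate (racemic) | CCOP(=O)(OCC)C(OC)C(=O)c1c(O)c(OC)c(OC)c(OC)c1OC
F3 | step 5 | (Z)-1-(2-hydroxy-3,4,5,6-tetramethoxyphenyl)-2-methoxy-3-{4-methoxy-3,5-bis[(triisopropylsilyl)oxy]phenyl}prop-2-en-1-one | CO/C(=C\c1cc(O[Si](C(C)C)(C(C)C)C(C)C)c(OC)c(O[Si](C(C)C)(C(C)C)C(C)C)c1)C(=O)c1c(O)c(OC)c(OC)c(OC)c1OC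
F4 | step 6 | 2-hydroxy-3,4,5,6-tetramethoxybenzoic acid | OC(=O)c1c(O)c(OC)c(OC)c(OC)c1OC
F5 | step 6 | 2-hydroxy-N,3,4,5,6-pentamethoxy-N-methylbenzamide | CON(C)C(=O)c1c(O)c(OC)c(OC)c(OC)c1OC
F6 | step 6 | sodium 2-[methoxy(methyl)carbamoyl]-3,4,5,6-tetramethoxyphenolate | [Na+].[O-]c1c(C(=O)N(C)OC)c(OC)c(OC)c(OC)c1OC
F7 | step 7 | rac-trans-3,5,6,7,8-pentamethoxy-2-{4-methoxy-3,5-bis[(triisopropylsilyl)oxy]phenyl}chroman-4-one (one enantiomer drawn) | CO[C@H]1[C@H](c2cc(O[Si](C(C)C)(C(C)C)C(C)C)c(OC)c(O[Si](C(C)C)(C(C)C)C(C)C)c2)Oc2c(OC)c(OC)c(OC)c(OC)c2C1=O
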